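**Plan** (target numbered as a benzo[7]annulene: spiro carbon C-5, CH2 C-6, CH(CH3) C-7 and C-8, CH(OBz) C-9; ring A = trimethoxybenzene ring, ring B = seven-membered ring, ring C = dimethoxycyclohexadienone)

1. Retrosynthesis: first open ring B at the bond between the spiro carbon of ring C and C-4a of ring A, which leaves a para-alkylated syringyl phenol; then remove the benzoate and the hydrogen pair at C-7 (alkene precursor); last, cut the ring A–C-9 bond and the C-8–C-7 bond together.
2. Enabling feature: the oxygen-bearing benzylic carbon C-9 and its methyl-bearing neighbour C-8 are read as the two carbons of a (Z)-propenylboron unit. The C-9–O bond is a former C–B bond, ring A is the group that migrates from boron to C-9, and C-7 is the carbon of an alkenyl triflate that palladium joins to C-8.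
3. Forward: silylated methoxyeugenol → arylacetone → (Z)-enol triflate; acenaphthoquinone → cis-diol → (Z)-propenylboronic ester. A three-component conjunctive coupling then joins the whole C18 chain. Oxidation, hydrogenation, benzoylation and desilylation follow; ring B and the spiro centre of ring C arise last by phenol oxidation.
4. Stereochemistry: C-9 and C-8 come from anti addition across the (Z)-alkene under a chiral palladium–bisphosphine catalyst, and C–B becomes C–O with retention. C-7 comes from hydroxyl-directed hydrogenation of the (Z)-trisubstituted alkene under allylic-strain control. The spiro carbon is not stereogenic.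

Key step: step 6

Assumption: the (Sp,Sp) enantiomer of MandyPhos is taken to give the (1R,2R) boronate 12; should the opposite sense be found, the (Rp,Rp) ligand is used.

Step 1
Reactants: 1 4-allyl-2,6-dimethoxyphenol
Product: 2 (4-allyl-2,6-dimethoxyphenoxy)tri(propan-2-yl)silane
Conditions: i-Pr3SiCl, imidazole, DMF, 40 °C
Reagents that add atoms: chlorotri(propan-2-yl)silane, CC(C)[Si](Cl)(C(C)C)C(C)C
Why: O-silylation of the phenol; the hindered aryl silyl ether should withstand the borate chemistry, basic peroxide and hydrogenation, and is later removed by fluoride without touching a benzoate.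

Step 2
Reactants: 2 (4-allyl-2,6-dimethoxyphenoxy)tri(propan-2-yl)silane
Product: 3 1-{3,5-dimethoxy-4-[tri(propan-2-yl)silyloxy]phenyl}propan-2-one
Conditions: PdCl2 (10 mol%), CuCl (1 equiv), O2 (1 atm), DMF/H2O (7:1), rt
Reagents that add atoms: water, O
Why: Tsuji–Wacker oxidation; Markovnikov hydroxypalladation of the terminal alkene should give the methyl ketone.

Step 3
Reactants: 3 1-{3,5-dimethoxy-4-[tri(propan-2-yl)silyloxy]phenyl}propan-2-one
Product: 4 (Z)-1-{3,5-dimethoxy-4-[tri(propan-2-yl)silyloxy]phenyl}prop-1-en-2-yl trifluoromethanesulfonate (aryl and triflate cis)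
Conditions: KN(SiMe3)2, THF, −78 °C; PhNTf2, −78 → 0 °C
Reagents that add atoms: N-phenylbis(trifluoromethanesulfonimide), O=S(=O)(N(c1ccccc1)S(=O)(=O)C(F)(F)F)C(F)(F)F
Why: Enol triflate formation; deprotonation at the more acidic benzylic CH2 should give the conjugated enolate with aryl trans to methyl, and O-sulfonylation fixes that (Z) geometry.

Step 4
Reactants: 5 acenaphthylene-1,2-dione (acenaphthoquinone)
Product: 6 cis-1,2-dimethyl-1,2-dihydroacenaphthylene-1,2-diol (meso diol, "mac diol")
Conditions: MeMgBr (3 equiv), THF, 0 °C → rt; aq NH4Cl; crystallization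
Reagents that add atoms: methylmagnesium bromide, C[Mg]Br
Why: Double Grignard 1,2-addition to the 1,2-dione; the cis (meso) diol, the isomer able to span boron, is taken on after crystallization.

Step 5
Reactants: 6 cis-1,2-dimethyl-1,2-dihydroacenaphthylene-1,2-diol; 7 (Z)-prop-1-en-1-ylboronic acid
Product: 8 (Z)-prop-1-en-1-ylboronic acid cis-1,2-dimethylacenaphthylene-1,2-diyl ester, (Z)-propenyl-B(mac)
Conditions: MgSO4, CH2Cl2, rt
Reagents that add atoms: none
Why: Condensation of a boronic acid with a cis-1,2-diol to the cyclic boronic ester; the alkene geometry is not touched.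

Step 6
Reactants: 9 5-bromo-1,2,3-trimethoxybenzene; 8 (Z)-propenyl-B(mac); 4 (Z)-enol triflate
Product: 12 B(mac) ester of (1R,2R,3Z)-4-{3,5-dimethoxy-4-[tri(propan-2-yl)silyloxy]phenyl}-2,3-dimethyl-1-(3,4,5-trimethoxyphenyl)but-3-en-1-ylboronic acid, via 3,4,5-trimethoxyphenyllithium 10 (not isolated), via lithium borate complex 11 (not isolated)
Conditions: 9, n-BuLi, THF, −78 °C; 8, −78 °C → rt; volatiles removed; Pd(OAc)2 (2 mol%), (Sp,Sp)-MandyPhos, Fe[C5H3(PPh2)(CH(NMe2)Ph)]2 (2.4 mol%), 4, THF, 60 °C
Reagents that add atoms: none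
Why: Aryllithium 10 adds to boron of 8 to give the four-coordinate borate 11; oxidative addition of triflate 4 to zerovalent palladium gives a cationic alkenyl complex of divalent palladium that binds the propenyl π bond of 11 and triggers a 1,2-shift of the trimethoxyphenyl group from boron to the boron-bearing carbon (ring A–C bond), while the neighbouring carbon is bound to palladium and then reductively eliminates with the alkenyl ligand (CH(CH3)–C(CH3)= bond). The closest known reaction type is the palladium/MandyPhos-catalysed conjunctive cross-coupling of β-substituted alkenyl-B(mac) borates with organolithiums and C(sp2) triflates. No ring is closed; the step joins three fragments into the complete C18 chain of the target. The two new stereocentres arise together: their relative configuration follows from the stereospecific anti addition of aryl and alkenyl across the (Z)-propenyl double bond, which places boron and methyl syn in the zigzag chain, and their absolute configuration from the alkene face chosen by the chiral bisphosphine–palladium complex. The step needs the metallate shift to win over direct Suzuki–Miyaura transmetallation of the propenyl or aryl group, which the hindered mac diolate on boron is there to secure, and aryl rather than oxygen migration, which is inherent to a diolate. The (Z) geometry of the triflate should be retained, so the silyloxyaryl ring ends up cis to the new methine, as step 8 requires.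

Step 7
Reactants: 12 B(mac) boronate
Product: 13 (1R,2S,3Z)-4-{3,5-dimethoxy-4-[tri(propan-2-yl)silyloxy]phenyl}-2,3-dimethyl-1-(3,4,5-trimethoxyphenyl)but-3-en-1-ol
Conditions: 30% H2O2, 3 M NaOH, THF, 0 °C → rt
Reagents that add atoms: hydrogen peroxide, OO
Why: Oxidation of the C–B bond by 1,2-migration of carbon from boron to oxygen, which proceeds with retention and should give the benzylic alcohol syn to the adjacent methyl.

Step 8
Reactants: 13 (Z)-homoallylic alcohol
Product: 14 (1R,2S,3R)-4-{3,5-dimethoxy-4-[tri(propan-2-yl)silyloxy]phenyl}-2,3-dimethyl-1-(3,4,5-trimethoxyphenyl)butan-1-ol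
Conditions: [Ir(cod)(PCy3)(py)]PF6 (5 mol%), H2 (1 atm), CH2Cl2, 0 °C → rt
Reagents that add atoms: none
Why: Hydroxyl-directed homogeneous hydrogenation; A(1,3) strain with the cis aryl group holds the allylic C–H in the alkene plane, and the carbinol oxygen binds iridium and delivers H2 to the face on the carbinol side, which should set the new CH(CH3) centre syn to the existing methyl (3R).

Step 9
Reactants: 14 saturated alcohol
Product: 15 (1R,2S,3R)-4-{3,5-dimethoxy-4-[tri(propan-2-yl)silyloxy]phenyl}-2,3-dimethyl-1-(3,4,5-trimethoxyphenyl)butyl benzoate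
Conditions: BzCl, pyridine, DMAP (cat.), CH2Cl2, 0 °C → rt
Reagents that add atoms: benzoyl chloride, O=C(Cl)c1ccccc1
Why: Nucleophile-catalysed O-acylation of the secondary alcohol, which does not touch the carbinol configuration.

Step 10
Reactants: 15 silyl ether benzoate
Product: 16 (1R,2S,3R)-4-(4-hydroxy-3,5-dimethoxyphenyl)-2,3-dimethyl-1-(3,4,5-trimethoxyphenyl)butyl benzoate
Conditions: Bu4NF, AcOH, THF, 0 °C
Reagents that add atoms: none
Why: Fluoride cleavage of the aryl silyl ether; buffering with acetic acid should keep the phenoxide from attacking the benzoate.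

Step 11
Reactants: 16 phenol
Product: 17 (7R,8S,9R)-2,3,3',4,5'-pentamethoxy-7,8-dimethyl-4'-oxo-6,7,8,9-tetrahydrospiro[benzo[7]annulene-5,1'-cyclohexa[2,5]diene]-9-yl benzoate (target)
Conditions: PhI(OAc)2 (1.1 equiv), CF3CH2OH, −40 → 0 °C
Reagents that add atoms: none
Why: Phenol oxidative dearomatization (para–ortho' coupling): the trivalent-iodine reagent should turn the phenol into a phenoxonium ion whose para carbon is attacked by C-2 of ring A (ortho and para to methoxy groups) in a seven-membered spiro closure, while the low temperature and the weakly nucleophilic fluoroalcohol hold back solvent capture and dienone–phenol rearrangement; no stereocentre is touched.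

**Compound list**

1 | 4-allyl-2,6-dimethoxyphenol | C=CCc1cc(OC)c(O)c(OC)c1 | starting material
2 | (4-allyl-2,6-dimethoxyphenoxy)tri(propan-2-yl)silane | C=CCc1cc(OC)c(O[Si](C(C)C)(C(C)C)C(C)C)c(OC)c1 | intermediate
3 | 1-{3,5-dimethoxy-4-[tri(propan-2-yl)silyloxy]phenyl}propan-2-one | CC(=O)Cc1cc(OC)c(O[Si](C(C)C)(C(C)C)C(C)C)c(OC)c1 | intermediate
4 | (Z)-1-{3,5-dimethoxy-4-[tri(propan-2-yl)silyloxy]phenyl}prop-1-en-2-yl trifluoromethanesulfonate | C/C(OS(=O)(=O)C(F)(F)F)=C/c1cc(OC)c(O[Si](C(C)C)(C(C)C)C(C)C)c(OC)c1 | intermediate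
5 | acenaphthylene-1,2-dione | O=C1C(=O)c2cccc3cccc1c23 | starting material
6 | cis-1,2-dimethyl-1,2-dihydroacenaphthylene-1,2-diol | C[C@]1(O)c2cccc3cccc(c23)[C@@]1(C)O | intermediate
7 | (Z)-prop-1-en-1-ylboronic acid | C/C=C\B(O)O | starting material
8 | (Z)-propenyl-B(mac) | C/C=C\B1O[C@@]2(C)c3cccc4cccc(c34)[C@@]2(C)O1 | intermediate
9 | 5-bromo-1,2,3-trimethoxybenzene | COc1cc(Br)cc(OC)c1OC | starting material
10 | 3,4,5-trimethoxyphenyllithium | [Li]c1cc(OC)c(OC)c(OC)c1 | intermediate (not isolated)
11 | lithium (Z)-propenyl(3,4,5-trimethoxyphenyl)borate of diol 6 | [Li+].C/C=C\[B-]1(c2cc(OC)c(OC)c(OC)c2)O[C@@]2(C)c3cccc4cccc(c34)[C@@]2(C)O1 | intermediate (not isolated)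
12 | B(mac) ester of (1R,2R,3Z)-4-{3,5-dimethoxy-4-[tri(propan-2-yl)silyloxy]phenyl}-2,3-dimethyl-1-(3,4,5-trimethoxyphenyl)but-3-en-1-ylboronic acid | COc1cc(/C=C(/C)[C@H](C)[C@@H](B2O[C@@]3(C)c4cccc5cccc(c45)[C@@]3(C)O2)c2cc(OC)c(OC)c(OC)c2)cc(OC)c1O[Si](C(C)C)(C(C)C)C(C)C | intermediate
13 | (1R,2S,3Z)-4-{3,5-dimethoxy-4-[tri(propan-2-yl)silyloxy]phenyl}-2,3-dimethyl-1-(3,4,5-trimethoxyphenyl)but-3-en-1-ol | COc1cc(/C=C(/C)[C@H](C)[C@@H](O)c2cc(OC)c(OC)c(OC)c2)cc(OC)c1O[Si](C(C)C)(C(C)C)C(C)C | intermediate
14 | (1R,2S,3R)-4-{3,5-dimethoxy-4-[tri(propan-2-yl)silyloxy]phenyl}-2,3-dimethyl-1-(3,4,5-trimethoxyphenyl)butan-1-ol | COc1cc(C[C@@H](C)[C@H](C)[C@@H](O)c2cc(OC)c(OC)c(OC)c2)cc(OC)c1O[Si](C(C)C)(C(C)C)C(C)C | intermediate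
15 | (1R,2S,3R)-4-{3,5-dimethoxy-4-[tri(propan-2-yl)silyloxy]phenyl}-2,3-dimethyl-1-(3,4,5-trimethoxyphenyl)butyl benzoate | COc1cc(C[C@@H](C)[C@H](C)[C@@H](OC(=O)c2ccccc2)c2cc(OC)c(OC)c(OC)c2)cc(OC)c1O[Si](C(C)C)(C(C)C)C(C)C | intermediate
16 | (1R,2S,3R)-4-(4-hydroxy-3,5-dimethoxyphenyl)-2,3-dimethyl-1-(3,4,5-trimethoxyphenyl)butyl benzoate | COc1cc(C[C@@H](C)[C@H](C)[C@@H](OC(=O)c2ccccc2)c2cc(OC)c(OC)c(OC)c2)cc(OC)c1O | intermediate
17 | (7R,8S,9R)-2,3,3',4,5'-pentamethoxy-7,8-dimethyl-4'-oxo-6,7,8,9-tetrahydrospiro[benzo[7]annulene-5,1'-cyclohexa[2,5]diene]-9-yl benzoate | COC1=CC2(C=C(OC)C1=O)C[C@@H](C)[C@H](C)[C@@H](OC(=O)c1ccccc1)c1cc(OC)c(OC)c(OC)c12 | target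

**Step count and risks**

Total steps: 11. Longest linear sequence: 9 steps (1, 2, 3, 6, 7, 8, 9, 10, 11 from compound 1).

Most likely to fail, first: step 6. The borate may transfer its propenyl or aryl group directly to palladium (Suzuki–Miyaura pathway), the secondary alkylpalladium intermediate may undergo β-hydride elimination before the hindered reductive elimination, or the face selection by the ligand may be weak.

Second: step 8. Hydrogen may be delivered from the methyl-side face if the hydroxyl fails to direct (giving the C-3 epimer), or the double bond may migrate before reduction and scramble the adjacent methyl centre. The fallback sets out from alcohol 13 and comes back at benzoate 15, so benzoylation moves ahead of the reduction. 13 is benzoylated (BzCl, pyridine, DMAP) to the alkenyl benzoate F1, which has no directing group. The alkene is then reduced under reagent control by asymmetric hydrogenation with a chiral iridium phosphinooxazoline complex, [Ir(cod)(PHOX)][B(C6H3(CF3)2)4], H2 (50 bar), CH2Cl2, with the ligand enantiomer chosen for the 3R centre.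

Third: step 11. The phenoxonium ion may be captured by solvent or at a methoxy-bearing ortho carbon, ring A may be over-oxidized by the iodine reagent, or the spirodienone may undergo acid-induced dienone–phenol rearrangement to the eight-membered biaryl. The fallback sets out from phenol 16 and comes back at target 17, with oxidation and ring closure separated. PhI(OAc)2 in methanol at 0 °C should give the isolable methanol adduct, the para-quinol methyl ether F2 (an ortho-quinone monoketal regioisomer would ionize to the same cation). BF3·OEt2 in CH2Cl2 at −78 °C would then ionize the methoxy group, and ring A closes ring B by Friedel–Crafts attack at the para carbon in the absence of oxidant.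

**Further compounds**

F1 | step 8 | (1R,2S,3Z)-4-{3,5-dimethoxy-4-[tri(propan-2-yl)silyloxy]phenyl}-2,3-dimethyl-1-(3,4,5-trimethoxyphenyl)but-3-en-1-yl benzoate | COc1cc(/C=C(/C)[C@H](C)[C@@H](OC(=O)c2ccccc2)c2cc(OC)c(OC)c(OC)c2)cc(OC)c1O[Si](C(C)C)(C(C)C)C(C)C
F2 | step 11 | (1R,2S,3R)-2,3-dimethyl-4-(1,3,5-trimethoxy-4-oxocyclohexa-2,5-dien-1-yl)-1-(3,4,5-trimethoxyphenyl)butyl benzoate | COC1=CC(OC)(C[C@@H](C)[C@H](C)[C@@H](OC(=O)c2ccccc2)c2cc(OC)c(OC)c(OC)c2)C=C(OC)C1=O
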